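**Retrosynthetic overview** (eremophilane numbering: C3 bears the ester oxygen, C4 and C5 the methyls, C5 is the quaternary ring-fusion carbon, C7 the isopropylidene, C8 the ketone, C9 the enol carbon, C10 the sp2 ring-fusion carbon; ring A = C1–C5/C10, ring B = C5–C10)
1. Target ⇒ removal of a 4-methoxybenzyl group from the C9 oxygen and Yamaguchi esterification of the C3 hydroxyl with the (Z,Z)-diene acid; the core alcohol ⇒ bicyclic C9–H enone by aldol/dehydration with acetone at C7 and by C9 oxygenation (epoxidation, isomerisation to the diosphenol).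
2. Bicyclic enone ⇒ monocyclic cyclobutanone by rhodium-catalysed C–C activation/alkyne insertion, which forms C5–C10 and C8–C9 together, so rings A and B appear in one step.
3. Enabling feature: ring B is a cyclohex-2-enone whose carbonyl C8 and quaternary C5 are linked through C7–C6, i.e. a cyclobutanone (C5–C6–C7–C8) with the C9=C10 unit inserted into its C8–C5 bond; C10 is also the ring-A atom tied to C5 through C4–C3–C2–C1, so an alkyne on that tether closes both rings.
4. Cyclobutanone ⇒ tertiary 1-(phenylthio)cyclopropyl carbinol (invertive ring expansion) ⇒ cyclopropyl ketone (Felkin–Anh MeLi addition, C5) ⇒ Evans syn-aldol of a propionyl oxazolidinone with a pent-4-ynal (C3, C4).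
5. Ring order: sacrificial cyclobutanone, then rings A and B together; the side-chain acid comes from an ynoate by syn-carbocupration and Mitsunobu angeloylation.

Key step: step 9

Remark: the Why lines use the eremophilane numbering given above. The epoxide of 15 and the aldol centre of 19 are drawn as the expected major epimers; both centres are erased in the following step, so either epimer serves.

**Step 1**
Reactants: 1 5-(trimethylsilyl)pent-4-yn-1-ol
Product: 2 5-(trimethylsilyl)pent-4-ynal
Conditions: PhI(OAc)2, TEMPO (cat.), CH2Cl2, rt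
Reagents that add atoms: none
Why: Oxoammonium (TEMPO) oxidation with PhI(OAc)2 as terminal oxidant converts the primary alcohol into the aldehyde without over-oxidation and without touching the silylated alkyne; no stereocentre is involved.

**Step 2**
Reactants: 3 (S)-4-benzyl-3-propanoyl-1,3-oxazolidin-2-one; 2 5-(trimethylsilyl)pent-4-ynal
Product: 5 (S)-4-benzyl-3-[(2S,3R)-3-hydroxy-2-methyl-7-(trimethylsilyl)hept-6-ynoyl]-1,3-oxazolidin-2-one, via Z-dibutylboron enolate 4 (not isolated)
Conditions: Bu2BOTf, iPr2NEt, CH2Cl2, −78 °C; then 2, −78 → 0 °C; H2O2, MeOH, pH 7 buffer, 0 °C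
Reagents that add atoms: none
Why: Evans syn-aldol reaction: the Z-boron enolate adds through a closed chair (Zimmerman–Traxler) transition state on the enolate face remote from the benzyl group of the auxiliary, which sets C4 and C3 as the syn pair (2S,3R in 5) that becomes the trans C3–O/C4–CH3 relationship of ring A.

**Step 3**
Reactants: 5 aldol adduct
Product: 6 (2S,3R)-3-hydroxy-N-methoxy-N,2-dimethyl-7-(trimethylsilyl)hept-6-ynamide
Conditions: MeNH(OMe)·HCl, AlMe3, CH2Cl2, 0 °C → rt
Reagents that add atoms: N,O-dimethylhydroxylamine hydrochloride CNOC.Cl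
Why: Weinreb amide formation by aluminium-amide transamidation, assisted by the free β-hydroxyl, releases the auxiliary and leaves C3 and C4 untouched.

**Step 4**
Reactants: 6 hydroxy Weinreb amide
Product: 7 (2S,3R)-N-methoxy-N,2-dimethyl-3-[(triisopropylsilyl)oxy]-7-(trimethylsilyl)hept-6-ynamide
Conditions: iPr3SiOTf, 2,6-lutidine, CH2Cl2, 0 °C
Reagents that add atoms: triisopropylsilyl triflate CC(C)[Si](OS(=O)(=O)C(F)(F)F)(C(C)C)C(C)C
Why: Silylation with a silyl triflate installs a bulky, non-chelating and acid-tolerant ether that enforces Felkin–Anh control in step 6 and survives steps 7 to 14; no stereocentre changes.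

**Step 5**
Reactants: 8 cyclopropyl phenyl sulfide; 7 silylated Weinreb amide
Product: 10 (2S,3R)-2-methyl-1-[1-(phenylsulfanyl)cyclopropyl]-3-[(triisopropylsilyl)oxy]-7-(trimethylsilyl)hept-6-yn-1-one, via 1-lithiocyclopropyl phenyl sulfide 9 (not isolated)
Conditions: 8, n-BuLi, THF, 0 °C; then 7, −78 → −30 °C; NH4Cl (aq)
Reagents that add atoms: none
Why: Weinreb ketone synthesis: the sulfur-stabilised cyclopropyllithium adds once to the N-methoxy-N-methylamide, whose chelated tetrahedral adduct collapses only on work-up, so the ketone forms without over-addition or epimerisation at C4.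

**Step 6**
Reactants: 10 cyclopropyl ketone
Product: 11 (2S,3S,4R)-3-methyl-2-[1-(phenylsulfanyl)cyclopropyl]-4-[(triisopropylsilyl)oxy]-8-(trimethylsilyl)oct-7-yn-2-ol
Conditions: MeLi, Et2O, −78 °C; NH4Cl (aq)
Reagents that add atoms: methyllithium [Li]C
Why: 1,2-Addition of MeLi under Felkin–Anh control (the silyl ether cannot chelate): with the C3 branch anti to the nucleophile and C4–H next to the bulky cyclopropyl substituent, methyl should add to the Re face of the ketone and set the tertiary carbinol centre C5 (2S in 11, hydroxyl syn to the C4 methyl).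

**Step 7**
Reactants: 11 tertiary cyclopropyl carbinol
Product: 12 (2R)-2-methyl-2-[(2R,3R)-3-[(triisopropylsilyl)oxy]-7-(trimethylsilyl)hept-6-yn-2-yl]cyclobutan-1-one
Conditions: p-TsOH·H2O (cat.), water-saturated benzene, 50 °C
Reagents that add atoms: water O
Why: Acid-induced cyclopropylcarbinyl-to-cyclobutyl ring expansion (semipinacol type) of the 1-(phenylthio)cyclopropyl carbinol: the cyclopropane C–C bond anti to the departing water migrates to C5 with inversion while sulfur stabilises the cyclobutyl cation, which is hydrolysed to the ketone, so the carbinol configuration is translated into the (R)-configured quaternary C5.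

**Step 8**
Reactants: 12 C-silylated alkynyl cyclobutanone
Product: 13 (2R)-2-methyl-2-[(2R,3R)-3-[(triisopropylsilyl)oxy]hept-6-yn-2-yl]cyclobutan-1-one
Conditions: K2CO3, MeOH, rt
Reagents that add atoms: none
Why: Methanolysis of the alkynyl C–Si bond (protodesilylation) frees the terminal alkyne while the silyl ether, which is inert to carbonate, and the non-enolisable quaternary centre stay intact.

**Step 9**
Reactants: 13 alkynyl cyclobutanone
Product: 14 (4aR,5R,6R)-4a,5-dimethyl-6-[(triisopropylsilyl)oxy]-4,4a,5,6,7,8-hexahydronaphthalen-2(3H)-one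
Conditions: [Rh(C2H4)2Cl]2 (5 mol %), P[3,5-(CF3)2C6H3]3 (20 mol %), 1,4-dioxane (0.02 M), 130 °C, sealed tube
Reagents that add atoms: none
Why: Monovalent rhodium adds oxidatively into the strained acyl–alkyl bond C8–C5 of the cyclobutanone to give an acyl(alkyl) rhodacycle of trivalent rhodium, the tethered alkyne inserts into this rhodacycle, and reductive elimination forms C5–C10 and C8–C9 and frees the catalyst. The closest known reaction type is the rhodium-catalysed intramolecular cut-and-sew (formal [4+2]) coupling of 2,2-disubstituted cyclobutanones with alkynes tethered at C2, which gives fused cyclohex-2-enones. Ring A closes by 6-exo-dig carbometalation of the alkyne (C5–C10), and ring B arises by two-carbon ring expansion of the four-membered ketone through a seven-membered rhodacycle (C8–C9 by reductive elimination). No new stereocentre is created: C5 is carried over with retention because the metal enters and leaves the C5–C bond on the same face, while the C3 and C4 substituents are spectators that lie equatorial in the forming ring A. The step needs site selectivity (C8–C5 over C8–C7) and chemoselectivity over CO extrusion and alkyne oligomerisation: the alkyne tether delivers the metal to the proximal bond and only that rhodacycle can be intercepted, the electron-poor triarylphosphine disfavours decarbonylation, and high dilution suppresses intermolecular alkyne coupling.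

**Step 10**
Reactants: 14 bicyclic enone
Product: 15 (4aR,5R,6R)-1,8a-epoxy-4a,5-dimethyl-6-[(triisopropylsilyl)oxy]octahydronaphthalen-2(1H)-one (epoxide oxygen cis to the C4a methyl drawn)
Conditions: H2O2 (30 %), NaOH (aq), MeOH, 0 °C → rt
Reagents that add atoms: hydrogen peroxide OO
Why: Weitz–Scheffer nucleophilic epoxidation of the enone: hydroperoxide adds axially to C10 and the enolate closes onto oxygen, expected mainly cis to the angular methyl by analogy with ring-fusion enones of steroids, and both epimers converge in step 11.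

**Step 11**
Reactants: 15 epoxy ketone
Product: 16 (4aR,5R,6R)-1-hydroxy-4a,5-dimethyl-6-[(triisopropylsilyl)oxy]-4,4a,5,6,7,8-hexahydronaphthalen-2(3H)-one
Conditions: KOH, MeOH/H2O, 60 °C, argon; then HCl (aq)
Reagents that add atoms: potassium hydroxide [K+].[OH-] (oxygen exchange at C9: the hydroxide oxygen enters, the epoxide oxygen leaves as water)
Why: Alkali-mediated isomerisation of an α,β-epoxy ketone to a diosphenol (hydroxide opening at C9 followed by E1cB loss of the C10 oxygen) gives the enolised 1,2-dione and erases the two epoxide stereocentres.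

**Step 12**
Reactants: 16 diosphenol
Product: 17 (4aR,5R,6R)-1-[(4-methoxybenzyl)oxy]-4a,5-dimethyl-6-[(triisopropylsilyl)oxy]-4,4a,5,6,7,8-hexahydronaphthalen-2(3H)-one
Conditions: 4-MeOC6H4CH2Cl, K2CO3, Bu4NI (cat.), DMF, rt
Reagents that add atoms: 4-methoxybenzyl chloride COc1ccc(CCl)cc1
Why: Williamson O-alkylation of the acidic diosphenol masks the C9 oxygen for the base and acylation steps that follow; C-alkylation at the fully substituted C10 is disfavoured.

**Step 13**
Reactants: 17 diosphenol 4-methoxybenzyl ether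
Product: 19 (4aR,5R,6R)-3-(2-hydroxypropan-2-yl)-1-[(4-methoxybenzyl)oxy]-4a,5-dimethyl-6-[(triisopropylsilyl)oxy]-4,4a,5,6,7,8-hexahydronaphthalen-2(3H)-one, via lithium enolate 18 (not isolated)
Conditions: LiN(iPr)2, THF, −78 °C; acetone, −78 °C; AcOH, −78 °C
Reagents that add atoms: acetone CC(C)=O
Why: Kinetic deprotonation at C7, the only sp3 α-carbon of the ketone, and aldol addition to acetone, quenched cold to avoid retro-aldol; the new C7 centre (substituent expected trans to the angular methyl) is erased in step 14.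

**Step 14**
Reactants: 19 aldol adduct
Product: 21 (4aR,5R,6R)-1-[(4-methoxybenzyl)oxy]-4a,5-dimethyl-3-(propan-2-ylidene)-6-[(triisopropylsilyl)oxy]-4,4a,5,6,7,8-hexahydronaphthalen-2(3H)-one, via tertiary mesylate 20 (not isolated)
Conditions: MsCl, Et3N, CH2Cl2, 0 °C; then DBU, rt
Reagents that add atoms: none
Why: Sulfene mesylation of the tertiary aldol hydroxyl and E1cB elimination with DBU give the conjugated tetrasubstituted isopropylidene ketone, the thermodynamically favoured alkene isomer.

**Step 15**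
Reactants: 21 silyl-protected dienone
Product: 22 (4aR,5R,6R)-6-hydroxy-1-[(4-methoxybenzyl)oxy]-4a,5-dimethyl-3-(propan-2-ylidene)-4,4a,5,6,7,8-hexahydronaphthalen-2(3H)-one
Conditions: Bu4NF, AcOH, THF, rt
Reagents that add atoms: none
Why: Fluoride cleavage of the silyl ether, buffered with AcOH, frees the C3 hydroxyl without touching the enol ether or the dienone; C3 retains its configuration.

**Step 16**
Reactants: 23 tert-butyldimethyl(prop-2-yn-1-yloxy)silane
Product: 25 tert-butyl 4-[(tert-butyldimethylsilyl)oxy]but-2-ynoate, via lithium acetylide 24 (not isolated)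
Conditions: n-BuLi, THF, −78 °C; then (t-BuOCO)2O, −78 → 0 °C
Reagents that add atoms: di-tert-butyl dicarbonate CC(C)(C)OC(=O)OC(=O)OC(C)(C)C
Why: C-Acylation of the lithium acetylide with di-tert-butyl dicarbonate gives the tert-butyl ynoate directly.

**Step 17**
Reactants: 25 ynoate
Product: 26 tert-butyl (Z)-4-[(tert-butyldimethylsilyl)oxy]-3-methylbut-2-enoate
Conditions: Me2CuLi (from CuI and MeLi), THF, −78 °C; MeOH then NH4Cl (aq) at −78 °C
Reagents that add atoms: lithium dimethylcuprate [Li+].C[Cu-]C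
Why: syn-Carbocupration (conjugate addition) of the ynoate and protonation of the alkenylcopper at low temperature with retention place methyl and hydrogen cis, which fixes the Z geometry (CH2O cis to the ester).

**Step 18**
Reactants: 26 silylated Z enoate
Product: 27 tert-butyl (Z)-4-hydroxy-3-methylbut-2-enoate
Conditions: HF·pyridine, pyridine, THF, 0 °C
Reagents that add atoms: none
Why: Desilylation under mildly acidic fluoride conditions frees the allylic alcohol without forming an alkoxide, so the hindered tert-butyl ester should not lactonise and the Z geometry is kept.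

**Step 19**
Reactants: 27 Z hydroxy ester; 28 angelic acid, (Z)-2-methylbut-2-enoic acid
Product: 29 tert-butyl (Z)-3-methyl-4-{[(Z)-2-methylbut-2-enoyl]oxy}but-2-enoate
Conditions: PPh3, DIAD, THF, 0 °C
Reagents that add atoms: none
Why: Mitsunobu esterification: the angelate anion displaces the activated primary allylic oxygen by SN2, so the angeloyl carbonyl is never activated and its Z geometry is not scrambled.

**Step 20**
Reactants: 29 tert-butyl diester
Product: 30 (Z)-3-methyl-4-{[(Z)-2-methylbut-2-enoyl]oxy}but-2-enoic acid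
Conditions: CF3CO2H, CH2Cl2, 0 °C
Reagents that add atoms: none
Why: Acidolysis of the tert-butyl ester (loss of isobutene) frees the acid while the allylic angelate and both Z alkenes tolerate cold CF3CO2H.

**Step 21**
Reactants: 30 side-chain acid; 22 core alcohol
Product: 32 4-methoxybenzyl ether of the target at the C9 oxygen (ester of 22 with 30 at the C3 hydroxyl), via mixed anhydride 31 (not isolated)
Conditions: 2,4,6-Cl3C6H2COCl, Et3N, toluene, rt; then 22, DMAP, rt
Reagents that add atoms: none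
Why: Yamaguchi esterification through the mixed anhydride acylates the equatorial C3 hydroxyl with retention at C3; pre-formed anhydride, catalytic DMAP and room temperature limit isomerisation of the Z enoate.

**Step 22**
Reactants: 32 protected target
Product: 33 CNP0228871.1, (3R,4R,5R)-9-hydroxy-3-{(Z)-3-methyl-4-[(Z)-2-methylbut-2-enoyloxy]but-2-enoyloxy}eremophila-7(11),9-dien-8-one
Conditions: CF3CO2H, anisole, CH2Cl2, 0 °C
Reagents that add atoms: none
Why: Acidolytic removal of the 4-methoxybenzyl enol ether (benzylic cation trapped by anisole) unveils the diosphenol under conditions that spare the two unsaturated esters.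

**Compound list**
1 | 5-(trimethylsilyl)pent-4-yn-1-ol | C[Si](C)(C)C#CCCCO | starting material
2 | 5-(trimethylsilyl)pent-4-ynal | C[Si](C)(C)C#CCCC=O | intermediate
3 | (S)-4-benzyl-3-propanoyl-1,3-oxazolidin-2-one | CCC(=O)N1[C@@H](Cc2ccccc2)COC1=O | starting material
4 | (S)-4-benzyl-3-[(Z)-1-(dibutylboranyloxy)prop-1-en-1-yl]-1,3-oxazolidin-2-one (Z-boron enolate, not isolated) | C/C=C(\OB(CCCC)CCCC)N1[C@@H](Cc2ccccc2)COC1=O | intermediate
5 | (S)-4-benzyl-3-[(2S,3R)-3-hydroxy-2-methyl-7-(trimethylsilyl)hept-6-ynoyl]-1,3-oxazolidin-2-one | C[Si](C)(C)C#CCC[C@@H](O)[C@H](C)C(=O)N1[C@@H](Cc2ccccc2)COC1=O | intermediate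
6 | (2S,3R)-3-hydroxy-N-methoxy-N,2-dimethyl-7-(trimethylsilyl)hept-6-ynamide | C[Si](C)(C)C#CCC[C@@H](O)[C@H](C)C(=O)N(C)OC | intermediate
7 | (2S,3R)-N-methoxy-N,2-dimethyl-3-[(triisopropylsilyl)oxy]-7-(trimethylsilyl)hept-6-ynamide | C[Si](C)(C)C#CCC[C@@H](O[Si](C(C)C)(C(C)C)C(C)C)[C@H](C)C(=O)N(C)OC | intermediate
8 | cyclopropyl phenyl sulfide | C1CC1Sc1ccccc1 | starting material
9 | 1-lithio-1-(phenylsulfanyl)cyclopropane (not isolated) | [Li]C1(CC1)Sc1ccccc1 | intermediate
10 | (2S,3R)-2-methyl-1-[1-(phenylsulfanyl)cyclopropyl]-3-[(triisopropylsilyl)oxy]-7-(trimethylsilyl)hept-6-yn-1-one | C[Si](C)(C)C#CCC[C@@H](O[Si](C(C)C)(C(C)C)C(C)C)[C@H](C)C(=O)C1(CC1)Sc1ccccc1 | intermediate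
11 | (2S,3S,4R)-3-methyl-2-[1-(phenylsulfanyl)cyclopropyl]-4-[(triisopropylsilyl)oxy]-8-(trimethylsilyl)oct-7-yn-2-ol | C[Si](C)(C)C#CCC[C@@H](O[Si](C(C)C)(C(C)C)C(C)C)[C@H](C)[C@](C)(O)C1(CC1)Sc1ccccc1 | intermediate
12 | (2R)-2-methyl-2-[(2R,3R)-3-[(triisopropylsilyl)oxy]-7-(trimethylsilyl)hept-6-yn-2-yl]cyclobutan-1-one | O=C1CC[C@]1(C)[C@@H](C)[C@H](O[Si](C(C)C)(C(C)C)C(C)C)CCC#C[Si](C)(C)C | intermediate
13 | (2R)-2-methyl-2-[(2R,3R)-3-[(triisopropylsilyl)oxy]hept-6-yn-2-yl]cyclobutan-1-one | O=C1CC[C@]1(C)[C@@H](C)[C@H](O[Si](C(C)C)(C(C)C)C(C)C)CCC#C | intermediate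
14 | (4aR,5R,6R)-4a,5-dimethyl-6-[(triisopropylsilyl)oxy]-4,4a,5,6,7,8-hexahydronaphthalen-2(3H)-one | CC(C)[Si](C(C)C)(C(C)C)O[C@@H]1CCC2=CC(=O)CC[C@]2(C)[C@H]1C | intermediate
15 | (4aR,5R,6R)-1,8a-epoxy-4a,5-dimethyl-6-[(triisopropylsilyl)oxy]octahydronaphthalen-2(1H)-one, epoxide oxygen cis to the C4a methyl | CC(C)[Si](C(C)C)(C(C)C)O[C@@H]1CC[C@]2(O3)[C@@H]3C(=O)CC[C@]2(C)[C@H]1C | intermediate
16 | (4aR,5R,6R)-1-hydroxy-4a,5-dimethyl-6-[(triisopropylsilyl)oxy]-4,4a,5,6,7,8-hexahydronaphthalen-2(3H)-one | CC(C)[Si](C(C)C)(C(C)C)O[C@@H]1CCC2=C(O)C(=O)CC[C@]2(C)[C@H]1C | intermediate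
17 | (4aR,5R,6R)-1-[(4-methoxybenzyl)oxy]-4a,5-dimethyl-6-[(triisopropylsilyl)oxy]-4,4a,5,6,7,8-hexahydronaphthalen-2(3H)-one | CC(C)[Si](C(C)C)(C(C)C)O[C@@H]1CCC2=C(OCc3ccc(OC)cc3)C(=O)CC[C@]2(C)[C@H]1C | intermediate
18 | lithium (4aR,5R,6R)-1-[(4-methoxybenzyl)oxy]-4a,5-dimethyl-6-[(triisopropylsilyl)oxy]-4,4a,5,6,7,8-hexahydronaphthalen-2-olate (not isolated) | CC(C)[Si](C(C)C)(C(C)C)O[C@@H]1CCC2=C(OCc3ccc(OC)cc3)C(O[Li])=CC[C@]2(C)[C@H]1C | intermediate
19 | (4aR,5R,6R)-3-(2-hydroxypropan-2-yl)-1-[(4-methoxybenzyl)oxy]-4a,5-dimethyl-6-[(triisopropylsilyl)oxy]-4,4a,5,6,7,8-hexahydronaphthalen-2(3H)-one, C3 substituent trans to the C4a methyl | CC(C)[Si](C(C)C)(C(C)C)O[C@@H]1CCC2=C(OCc3ccc(OC)cc3)C(=O)[C@H](C(C)(C)O)C[C@]2(C)[C@H]1C | intermediate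
20 | methanesulfonate of the tertiary hydroxyl of 19 (not isolated) | CC(C)[Si](C(C)C)(C(C)C)O[C@@H]1CCC2=C(OCc3ccc(OC)cc3)C(=O)[C@H](C(C)(C)OS(C)(=O)=O)C[C@]2(C)[C@H]1C | intermediate
21 | (4aR,5R,6R)-1-[(4-methoxybenzyl)oxy]-4a,5-dimethyl-3-(propan-2-ylidene)-6-[(triisopropylsilyl)oxy]-4,4a,5,6,7,8-hexahydronaphthalen-2(3H)-one | CC(C)[Si](C(C)C)(C(C)C)O[C@@H]1CCC2=C(OCc3ccc(OC)cc3)C(=O)C(=C(C)C)C[C@]2(C)[C@H]1C | intermediate
22 | (4aR,5R,6R)-6-hydroxy-1-[(4-methoxybenzyl)oxy]-4a,5-dimethyl-3-(propan-2-ylidene)-4,4a,5,6,7,8-hexahydronaphthalen-2(3H)-one | O[C@@H]1CCC2=C(OCc3ccc(OC)cc3)C(=O)C(=C(C)C)C[C@]2(C)[C@H]1C | intermediate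
23 | tert-butyldimethyl(prop-2-yn-1-yloxy)silane | C#CCO[Si](C)(C)C(C)(C)C | starting material
24 | lithium 3-[(tert-butyldimethylsilyl)oxy]prop-1-yn-1-ide (not isolated) | [Li]C#CCO[Si](C)(C)C(C)(C)C | intermediate
25 | tert-butyl 4-[(tert-butyldimethylsilyl)oxy]but-2-ynoate | CC(C)(C)OC(=O)C#CCO[Si](C)(C)C(C)(C)C | intermediate
26 | tert-butyl (Z)-4-[(tert-butyldimethylsilyl)oxy]-3-methylbut-2-enoate | CC(C)(C)[Si](C)(C)OC/C(C)=C\C(=O)OC(C)(C)C | intermediate
27 | tert-butyl (Z)-4-hydroxy-3-methylbut-2-enoate | OC/C(C)=C\C(=O)OC(C)(C)C | intermediate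
28 | angelic acid, (Z)-2-methylbut-2-enoic acid | C/C=C(/C)C(=O)O | starting material
29 | tert-butyl (Z)-3-methyl-4-{[(Z)-2-methylbut-2-enoyl]oxy}but-2-enoate | C/C=C(/C)C(=O)OC/C(C)=C\C(=O)OC(C)(C)C | intermediate
30 | (Z)-3-methyl-4-{[(Z)-2-methylbut-2-enoyl]oxy}but-2-enoic acid | C/C=C(/C)C(=O)OC/C(C)=C\C(=O)O | intermediate
31 | mixed anhydride of 30 with 2,4,6-trichlorobenzoic acid (not isolated) | C/C=C(/C)C(=O)OC/C(C)=C\C(=O)OC(=O)c1c(Cl)cc(Cl)cc1Cl | intermediate
32 | C9-O-(4-methoxybenzyl) ether of the target | C/C=C(/C)C(=O)OC/C(C)=C\C(=O)O[C@@H]1CCC2=C(OCc3ccc(OC)cc3)C(=O)C(=C(C)C)C[C@]2(C)[C@H]1C | intermediate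
33 | CNP0228871.1, (3R,4R,5R)-9-hydroxy-3-{(Z)-3-methyl-4-[(Z)-2-methylbut-2-enoyloxy]but-2-enoyloxy}eremophila-7(11),9-dien-8-one | C/C=C(/C)C(=O)OC/C(C)=C\C(=O)O[C@@H]1CCC2=C(O)C(=O)C(=C(C)C)C[C@]2(C)[C@H]1C | target

**Step count and risks**
Total steps: 22. Longest linear sequence: 17 (steps 1–15, 21, 22); the side-chain acid takes steps 16–20.

Steps most likely to fail:

1. Step 9. CO extrusion from the acyl rhodacycle (ring contraction to a cyclopropane) or oligomerisation of the terminal alkyne may outrun the insertion. The fallback sets out from Weinreb amide 7 and comes back at enone 14; it builds ring A first and ring B by Robinson annulation. MeMgBr (THF, 0 °C) would convert 7 into the methyl ketone (3S,4R)-3-methyl-4-[(triisopropylsilyl)oxy]-8-(trimethylsilyl)oct-7-yn-2-one F1. SmI2 (THF, HMPA, t-BuOH) would close ring A by 6-exo-dig ketyl–alkyne cyclisation to the tertiary allylic alcohol (2S,3R)-1,2-dimethyl-3-[(triisopropylsilyl)oxy]-6-[(trimethylsilyl)methylidene]cyclohexan-1-ol F2 (carbinol epimers of no consequence). Ozonolysis (O3, CH2Cl2/MeOH, −78 °C; Me2S) of the exocyclic vinylsilane would give the α-hydroxy ketone (3S,4R)-2-hydroxy-2,3-dimethyl-4-[(triisopropylsilyl)oxy]cyclohexan-1-one F3, and SmI2 (THF/MeOH) would cleave the α-hydroxyl reductively to the ring-A ketone (3R,4R)-2,3-dimethyl-4-[(triisopropylsilyl)oxy]cyclohexan-1-one F4 (C2 epimerisable). Robinson annulation of F4 with but-3-en-2-one (KOH, EtOH, 0 °C, then reflux) would add the more substituted enolate anti to the C4 methyl (C5–C6 bond, cis-dimethyl) and close ring B by aldol condensation (C9=C10), giving 14.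

2. Step 7. Ionisation to a free cyclopropylcarbinyl cation would let the ring bond migrate to either face of C5 (loss of stereochemical fidelity), and elimination may compete. The fallback sets out from carbinol 11 and comes back at cyclobutanone 12; it runs the rearrangement through a discrete epoxide under non-protic conditions. S-Methylation (MeOTf, CH2Cl2, 0 °C) would give the sulfonium salt [1-((2S,3S,4R)-2-hydroxy-3-methyl-4-[(triisopropylsilyl)oxy]-8-(trimethylsilyl)oct-7-yn-2-yl)cyclopropyl](methyl)(phenyl)sulfonium triflate F5. KOt-Bu (THF, 0 °C) would make the alkoxide displace methyl phenyl sulfide at the cyclopropyl carbon, giving the oxaspiropentane (2S)-2-methyl-2-[(2S,3R)-3-[(triisopropylsilyl)oxy]-7-(trimethylsilyl)hept-6-yn-2-yl]-1-oxaspiro[2.2]pentane F6 with C5 unchanged. LiBF4 (benzene, rt) would then trigger the epoxide-to-cyclobutanone rearrangement with inversion at C5, giving 12.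

3. Step 6. Facial selectivity may be poor, because the α-methyl and β-silyloxy substituents of ketone 10 are syn and the nucleophile is small. The fallback sets out from hydroxy amide 6 and comes back at carbinol 11; it exchanges the roles of nucleophile and electrophile and uses chelation control. MeMgBr (excess, THF, 0 °C) would give the β-hydroxy methyl ketone (3S,4R)-4-hydroxy-3-methyl-8-(trimethylsilyl)oct-7-yn-2-one F7. Excess 1-lithiocyclopropyl phenyl sulfide 9 (THF, −78 °C, MgBr2·OEt2 as an optional additive) would first form the metal alkoxide and then add to the six-membered chelate from the face opposite to the C4 methyl and the C3 chain, which sit on the same face. This would give the diol (2S,3S,4R)-3-methyl-2-[1-(phenylsulfanyl)cyclopropyl]-8-(trimethylsilyl)oct-7-yne-2,4-diol F8 with the C5 configuration of 11. iPr3SiOTf (1 equiv), 2,6-lutidine, CH2Cl2, −78 °C would silylate only the secondary hydroxyl, giving 11.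

**Further compounds**
F1 | step 9 | (3S,4R)-3-methyl-4-[(triisopropylsilyl)oxy]-8-(trimethylsilyl)oct-7-yn-2-one | C[Si](C)(C)C#CCC[C@@H](O[Si](C(C)C)(C(C)C)C(C)C)[C@H](C)C(C)=O
F2 | step 9 | (2S,3R)-1,2-dimethyl-3-[(triisopropylsilyl)oxy]-6-[(trimethylsilyl)methylidene]cyclohexan-1-ol | CC(C)[Si](C(C)C)(C(C)C)O[C@@H]1CCC(=C[Si](C)(C)C)C(C)(O)[C@H]1C
F3 | step 9 | (3S,4R)-2-hydroxy-2,3-dimethyl-4-[(triisopropylsilyl)oxy]cyclohexan-1-one | CC(C)[Si](C(C)C)(C(C)C)O[C@@H]1CCC(=O)C(C)(O)[C@H]1C
F4 | step 9 | (3R,4R)-2,3-dimethyl-4-[(triisopropylsilyl)oxy]cyclohexan-1-one | CC(C)[Si](C(C)C)(C(C)C)O[C@@H]1CCC(=O)C(C)[C@H]1C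
F5 | step 7 | [1-((2S,3S,4R)-2-hydroxy-3-methyl-4-[(triisopropylsilyl)oxy]-8-(trimethylsilyl)oct-7-yn-2-yl)cyclopropyl](methyl)(phenyl)sulfonium triflate | C[Si](C)(C)C#CCC[C@@H](O[Si](C(C)C)(C(C)C)C(C)C)[C@H](C)[C@](C)(O)C1(CC1)[S+](C)c1ccccc1.[O-]S(=O)(=O)C(F)(F)F
F6 | step 7 | (2S)-2-methyl-2-[(2S,3R)-3-[(triisopropylsilyl)oxy]-7-(trimethylsilyl)hept-6-yn-2-yl]-1-oxaspiro[2.2]pentane | C[Si](C)(C)C#CCC[C@@H](O[Si](C(C)C)(C(C)C)C(C)C)[C@H](C)[C@]1(C)OC12CC2
F7 | step 6 | (3S,4R)-4-hydroxy-3-methyl-8-(trimethylsilyl)oct-7-yn-2-one | C[Si](C)(C)C#CCC[C@@H](O)[C@H](C)C(C)=O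
F8 | step 6 | (2S,3S,4R)-3-methyl-2-[1-(phenylsulfanyl)cyclopropyl]-8-(trimethylsilyl)oct-7-yne-2,4-diol | C[Si](C)(C)C#CCC[C@@H](O)[C@H](C)[C@](C)(O)C1(CC1)Sc1ccccc1
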